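South-east and west are two runs of one recipe that differ in the charge of starting material, and both were read at 4.00 min, the time asked of delta and eta. We measure each flask by its reach, the natural logarithm of charged over left. A pseudo-first-order loss whose rate constant is independent of the charge gives equal reach at equal time.

common to all: free catalyst 0.42 µM
- south-east: starting material 1.4 × 10⁻⁴ M; partner 0.36 mM; run made earlier
- west: starting material 2.1 × 10⁻⁴ M; partner 0.36 mM; run made earlier
- delta: starting material 2.0 × 10⁻⁴ M; partner 0.360 mM; time 4.0 min
- eta: starting material 1.0 × 10⁻⁴ M; partner 0.360 mM; time 4.0 min

- south-east (time / min: product / %, starting material / %): 1.00: 40.1, 59.4; 2.00: 47.3, 52.5; 3.00: 50.8, 49.7; 4.00: 51.9, 47.8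
- west (time / min: product / %, starting material / %): 0.333: 22.5, 77.4; 0.667: 31.5, 68.1; 1.50: 40.4, 59.4; 4.00: 47.2, 52.8

(each reading ± 0.3 percentage points)

* which of the two ends with the higher amount of product, in percent of the starting material charged ("neither" if they lie within 2 percentage points) (delta / eta / neither)
* product at the end, in percent of the starting material charged, delta
* product at the end, in percent of the starting material charged, eta



South-east left 47.8% of its starting material, a reach of 0.738, and west left 52.8%, a reach of 0.639. Our first estimate was one common reach for delta and eta, but it fails: the two readings lie 5 percentage points apart, more than the scatter of 0.3 points, so we read the reach of west as smaller than that of south-east. Product and starting material sum to 99.7% in south-east and 100% in west at that time, so we take product as the charge minus what is left.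

So we keep west as the large term and compute just the correction, a fall in reach with charge of 1.42 mM⁻¹. We then reckon the reach of delta at 4.0 min as 0.653, which means 47.9% product. For eta we reckon a reach of 0.795, which means 54.8%.

The objection is that the charge of eta lies below those of both runs, so part of its correction of 0.156 is extrapolated. Making the inverse of reach the straight line instead gives eta 55.5%. That shift of 0.70 points is smaller than the lead of 6.9 points that we reckon for eta over delta, and that reckoned lead exceeds the margin of 2 points.

The forecast names eta, with 47.9% for delta and 55.5% for eta, and reads the smaller reach of west thus: “higher loading kills the catalyst slightly faster”. Its eta stands 0.70 points above our straight line in reach.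

    2 free catalyst → spent catalyst (k = 60000 L mol⁻¹ s⁻¹)
    partner → decomposed reagent (k = 0.00603 s⁻¹)
    starting material + partner + free catalyst → product + free catalyst, rate k3*[starting material]*[partner]*[free catalyst]/(1 + ([starting material]/sat3)) (0.476 mM, k = 1.91 × 10⁸ L² mol⁻² s⁻¹)

Delta ends at 47.4% and eta at 55.0%, so eta gives more. Free catalyst stands at 7.64% of its charge in delta and at 7.64% in eta at 4.00 min. The reach of delta comes out as 0.642 against the 0.653 we reckoned. The neighbour of delta charged with 1.7 × 10⁻⁶ M of free catalyst, 4.05 times the charge of delta, ends with 64.3% product, a reach of 1.03, which is 1.58 times our 0.653.

The runs come from a simulation from invented constants; scatter was added.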